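(The numbers in the tables stem from a simulated flask with constants of no real substance, and the scatter is random.)

A small charge of starting material, 0.049 M, sits in the first phase while its reagent waits in the second phase, and you want to know what this flask holds at 10 d, given one earlier run, the alder run, with more reagent.

| setting | alder | flask |
|---|---|---|
| starting material | 0.049 M | 0.049 M |
| reagent in the second phase | 0.39 M | 0.196 M |
| remark | run made earlier |  |
| time |  | 10 d |
| volume of the second phase over the first |  | 1.0 |

- alder (time / d: target / %, starting material / %): 0.250: 1.5, 95.7; 0.417: 1.7, 91.2; 0.625: 1.9, 86.5; 1.04: 2.2, 76.4; 1.67: 6.0, 61.5; 3.00: 9.6, 36.8

(scatter of a reading: 0.5 percentage points)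

- how much target there is at 10 d, in percent of the starting material charged
- part of the starting material charged that has reacted at 10 d

- in the second phase: reagent in the second phase; everything else is in the first
- charges count per volume of the first phase; a concentration in a rate is the amount of a species over the volume of its own phase; every rate counts per litre of the first phase
- the earlier runs hold the two phases in the same ratio of volumes as the flask asked about
- what has gone from starting material into another species counts as reacted, even if it can come back

If loss follows what is present, the rate integrates to c(starting material) = charge × exp(−k t). So take the natural logarithm of charge over what is left and divide by the time: the last alder reading, 36.8% left at 3.00 d, gives 0.333 d⁻¹, and this is the loss constant, an apparent first-order constant. It is a rough average up to that reading and no true constant, since the same reckoning gives 0.176 d⁻¹ at the first alder reading and 0.259 d⁻¹ at the fourth, less than at the last and climbing from each reading to the next, a steady drift rather than scatter, so the alder loss is not first order and what I carry forward from it is a rough estimate.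

Turn the time first: carried to 10 d, the constant leaves 3.57%, so 96.4% has reacted. Then turn the reagent: this flask has half the alder charge, and a constant that followed that charge in proportion would leave 18.7%, so 81.3% has reacted. One run cannot say which holds, so I commit to that range for the reacted part and to nothing for the target.

The forecast gives 15% of target and 88% reacted, on the ground that “If the rate scales with reagent concentration, halving it gives about 11 %/d”; its figure lies inside my range but comes from a straight-line fall, not from my constant.

The flask gives 10.2% of target and 94.0% reacted, and this is what runs in it:

    reagent in the reaction phase ⇌ reagent in the second phase, rate k1*([reagent in the reaction phase] - [reagent in the second phase]/K1) per volume of the first phase (partition coefficient = 23.0, kL = 1.86 × 10⁻⁴ min⁻¹)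
    starting material + reagent in the reaction phase → target (k = 0.0479 M⁻¹ min⁻¹)
    starting material ⇌ dormant form (K = 5.10, k = 1.18 × 10⁻⁴ min⁻¹)
    starting material + target → side product (k = 0.0177 M⁻¹ min⁻¹)

Changed by itself from the alder run at its last reading, time takes the reacted part from 62.8% to 98.7%, and reagent takes it to 51.5%. The flask's own loss constant, from 6.0% left, is 0.281 d⁻¹, which is 0.844 of the alder value. At 1.78 d the forward rate from starting material to dormant form is 3.0 times its rate to target. That forward rate contains no reagent term. Carried to the same flask read at 2.5 d, the constant leaves 49.5%, where that neighbour holds 55%.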